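Ring C of the flavanone half is disconnected at its aryl ether bond O1–C8a, which exposes a secondary benzylic alcohol at C2 and an ortho-brominated ring A. A copper-catalysed intramolecular O-arylation closes ring C in one operation without touching the C2–O bond, so the C2 configuration, set earlier by asymmetric transfer hydrogenation, is carried through. The step exploits the chain C2–C3–C4–C4a, which holds O1 over C8a of ring A. The precursor is a 2-(flavon-8-yl)-1,3-diarylpropane-1,3-diol: C4 stays a carbinol so that no enolisation or retro-aldol pathway exists under base, is oxidised afterwards, and C3 then equilibrates to trans. The 7''-oxygen travels as a MOM ether and is sulfated before final hydrogenolysis.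

Key step: step 10

Numbering: the flavanone half is numbered O1, C2, C3, C4, C4a–C8a with ring B on C2; the apigenin half carries double primes (C8'' is bonded to C3). "Fl" stands for 5-(benzyloxy)-2-[4-(benzyloxy)phenyl]-7-(methoxymethoxy)-4-oxo-4H-chromen-8-yl.

Remark: in step 8 the 4-benzyloxyphenyl ring is assumed to direct the transfer hydrogenation as the aryl group of a simple aryl ketone does, so that the (R,R)-TsDPEN catalyst gives the (R)-carbinol; the enantiomeric catalyst would be used if a test run showed the opposite sense.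

Step 1
Reactants: 1 apigenin
Product: 2 7-O-MOM-apigenin
Conditions: MOMCl (1.05 equiv), K2CO3 (1.1 equiv), DMF, 0 °C to rt
Reagents that add atoms: chloromethyl methyl ether, COCCl
Why: Williamson-type O-alkylation: the 7-OH, para to the C4 carbonyl through ring A, is the most acidic phenol, whereas the 5-OH is tied up in a hydrogen bond to the carbonyl and the 4'-OH is less acidic, so one equivalent of the chloromethyl ether should be taken up at O7.

Step 2
Reactants: 2 7-O-MOM-apigenin
Product: 3 5,4'-di-O-benzyl-7-O-MOM-apigenin
Conditions: BnBr (3 equiv), K2CO3 (3 equiv), KI (cat.), DMF, 70 °C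
Reagents that add atoms: benzyl bromide, BrCc1ccccc1
Why: Williamson ether synthesis under forcing conditions (DMF, heat, iodide catalysis), which are needed to alkylate the chelated 5-OH as well as the 4'-OH and which the MOM acetal tolerates.

Step 3
Reactants: 3 5,4'-di-O-benzyl-7-O-MOM-apigenin
Product: 4 8-iodo-5,4'-di-O-benzyl-7-O-MOM-apigenin
Conditions: iodine (1.05 equiv), AgO2CCF3 (1.05 equiv), NaHCO3, CH2Cl2, 0 °C to rt, dark
Reagents that add atoms: iodine, [I][I]
Why: Electrophilic aromatic iodination by the trifluoroacetyl hypoiodite formed in situ: C8 is ortho to O7, para to O5 and flanked on its other side only by the ring oxygen, so it should react ahead of C6 (wedged between two alkoxy groups) and of the enone-deactivated 4-benzyloxyphenyl ring, while the hydrogen carbonate buffer protects the MOM group.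

Step 4
Reactants: 4 8-iodo-5,4'-di-O-benzyl-7-O-MOM-apigenin; 5 1-[4-(benzyloxy)phenyl]ethanone (1.5 equiv)
Product: 6 8-[2-(4-benzyloxyphenyl)-2-oxoethyl]flavone (deoxybenzoin)
Conditions: Pd2(dba)3 (2.5 mol%), XPhos (6 mol%), K3PO4 (2.5 equiv), toluene, 90 °C
Reagents that add atoms: none
Why: Palladium-catalysed α-arylation of a ketone enolate: the bulky dialkylbiarylphosphine supports oxidative addition and C–C reductive elimination at the doubly ortho-substituted iodide, the mild phosphate base spares the flavone, and the congested product should resist a second arylation.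

Step 5
Reactants: 7 1,3-bis(benzyloxy)-5-bromobenzene
Product: 8 2,4-bis(benzyloxy)-6-bromobenzaldehyde
Conditions: POCl3 (1.5 equiv), DMF, 0 to 70 °C; then ice-water
Reagents that add atoms: N,N-dimethylformamide, CN(C)C=O; water, O
Why: Vilsmeier–Haack formylation: the chloroiminium ion attacks the position ortho to bromine, which is para to one benzyloxy group and ortho to the other, in preference to the more crowded position between the two benzyloxy groups, as the dimethoxy analogue is known to behave.

Step 6
Reactants: 6 deoxybenzoin; 8 2,4-bis(benzyloxy)-6-bromobenzaldehyde (1.2 equiv)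
Product: 9 aldol adduct (β-hydroxy ketone, stereoisomer mixture)
Conditions: LiN(SiMe3)2 (1.1 equiv), THF, −78 °C; then 8, −78 to −40 °C; AcOH (1.2 equiv) at −78 °C
Reagents that add atoms: none
Why: Aldol addition of the lithium enolate of 6, whose ketone-activated benzylic CH2 is the only acidic site, to the aldehyde at −78 °C with a cold acidic quench to forestall retro-aldol cleavage; no stereocontrol is sought because the carbinol is oxidised in step 7 and the carbon between the carbonyls becomes epimerisable.

Step 7
Reactants: 9 aldol adduct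
Product: 10 2-(Fl)-1,3-diarylpropane-1,3-dione
Conditions: Dess–Martin periodinane (1.5 equiv), NaHCO3, CH2Cl2, 0 °C to rt
Reagents that add atoms: none
Why: Dess–Martin oxidation of the secondary benzylic alcohol to the ketone under buffered, non-basic conditions in which the aldol adduct cannot revert.

Step 8
Reactants: 10 2-(Fl)-1,3-diarylpropane-1,3-dione
Product: 11 (3R)-β-hydroxy ketone (epimers at the carbon bearing Fl)
Conditions: RuCl(p-cymene)[(R,R)-TsDPEN] (2 mol%), HCO2H/Et3N (5:2), DMF, 30 °C
Reagents that add atoms: none
Why: Noyori–Ikariya asymmetric transfer hydrogenation with dynamic kinetic resolution: only the unhindered 4-benzyloxyphenyl ketone can reach the Ru–H/N–H site (the other carbonyl carries two ortho substituents), hydride is delivered to one carbonyl face under catalyst control to set the (R)-carbinol that becomes C2, the acidic C–H between the carbonyls interconverts the enantiomers of 10, and the acidic medium keeps the β-hydroxy ketone from retro-aldol cleavage.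

Step 9
Reactants: 11 (3R)-β-hydroxy ketone
Product: 12 (1S,3R)-syn-1,3-diol (epimers at the carbon bearing Fl)
Conditions: Et2BOMe (1.1 equiv), NaBH4 (1.2 equiv), THF/MeOH (4:1), −78 °C; then MeOH co-evaporation
Reagents that add atoms: none
Why: Narasaka–Prasad reduction: the boron chelate of the β-hydroxy ketone activates the hindered carbonyl toward borohydride at −78 °C, where the flavone carbonyl is inert, and directs hydride to give the 1,3-syn diol, so that C4 is a carbinol and neither enolisation nor retro-aldol cleavage is possible in the basic step that follows.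

Step 10
Reactants: 12 (1S,3R)-syn-1,3-diol
Product: 13 (2R,4S)-flavan-4-ol (epimers at C3)
Conditions: CuI (10 mol%), 3,4,7,8-tetramethyl-1,10-phenanthroline (20 mol%), Cs2CO3 (2 equiv), toluene (0.02 M), 110 °C, argon
Reagents that add atoms: none
Why: Ullmann-type copper-catalysed intramolecular O-arylation: the alkoxide of the C2 carbinol binds monovalent copper, the ortho C8a–Br bond of ring A is activated at the metal and C–O reductive elimination from the aryl copper alkoxide forms O1–C8a. The closest known reaction type is the copper/phenanthroline etherification of aryl bromides with secondary aliphatic alcohols, here run intramolecularly. Ring C closes in a 6-exo sense at the sp2 carbon C8a, the bromide leaving from outside the new six-membered ring, through a seven-membered copper-containing ring that contracts on reductive elimination. No stereocentre is created: the (R) configuration at C2 is retained because only the O–H bond of the carbinol is broken, and with C4 at the carbinol level there is no acidic C3–H and no retro-aldol pathway under the carbonate base. The step needs chemoselectivity between the two hydroxyls, which ring size secures, since arylation of the C4 oxygen would give a four-membered ring whereas the C2 oxygen is held four carbons from C8a. High dilution and exclusion of air guard against intermolecular etherification and copper-mediated oxidation of the benzylic carbinols.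

Step 11
Reactants: 13 (2R,4S)-flavan-4-ol
Product: 15 (2R,3S)-trans-flavanone 7''-O-MOM ether, via C3-epimeric flavanone mixture 14 (not isolated)
Conditions: Dess–Martin periodinane (1.5 equiv), NaHCO3, CH2Cl2, 0 °C to rt; aqueous work-up; then DBU (0.1 equiv), CH2Cl2, 0 °C to rt
Reagents that add atoms: none
Why: Dess–Martin oxidation of the only free hydroxyl restores the C4 ketone, after which catalytic DBU equilibrates the now acidic C3–H through the enolate to the thermodynamically preferred 2,3-trans (diequatorial) isomer, which sets the (3S) centre while C2 is untouched because reprotonation of the enolate is far faster than endocyclic β-elimination of the aryloxide.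

Step 12
Reactants: 15 (2R,3S)-trans-flavanone 7''-O-MOM ether
Product: 16 (2R,3S)-7''-hydroxy pentabenzyl ether
Conditions: ZnBr2 (1.5 equiv), n-PrSH (3 equiv), CH2Cl2, 0 °C, 15 min
Reagents that add atoms: none
Why: Lewis-acid-assisted transacetalisation of the MOM group onto the thiol cleaves the aryl MOM ether within minutes at 0 °C, leaves the benzyl ethers intact and avoids the protic acid and heat under which the freed 7''-OH could add to the C4 ketone and dehydrate.

Step 13
Reactants: 16 (2R,3S)-7''-hydroxy pentabenzyl ether
Product: 17 sodium 7''-O-sulfate pentabenzyl ether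
Conditions: SO3·pyridine (5 equiv), pyridine, rt to 40 °C; then aq. NaHCO3
Reagents that add atoms: sulfur trioxide–pyridine complex, O=S(=O)([O-])[n+]1ccccc1; sodium hydrogen carbonate, [Na+].OC(=O)[O-]
Why: O-sulfation of a phenol with the sulfur trioxide–pyridine complex: the 7''-OH is the only free hydroxyl, so no site selectivity is needed, and conversion to the sodium salt removes the pyridine that would inhibit the hydrogenolysis.

Step 14
Reactants: 17 sodium 7''-O-sulfate pentabenzyl ether
Product: 18 CNP0271389.1 (target)
Conditions: H2 (1 atm), Pd/C (10 wt%), THF/MeOH, rt; then HCl (1.0 equiv, 0.1 M), 0 °C, reversed-phase desalting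
Reagents that add atoms: none
Why: Catalytic hydrogenolysis of the five benzyl ethers under neutral conditions that aryl sulfate salts withstand, stopped at the uptake required for five benzyl groups so that the flavone C2''=C3'' bond and the C4 ketone are not reduced, followed by cold, stoichiometric acidification to the hydrogen sulfate.

Compound list

1 | apigenin, 5,7-dihydroxy-2-(4-hydroxyphenyl)-4H-chromen-4-one | O=c1cc(-c2ccc(O)cc2)oc2cc(O)cc(O)c12 | starting material
2 | 5-hydroxy-2-(4-hydroxyphenyl)-7-(methoxymethoxy)-4H-chromen-4-one | COCOc1cc(O)c2c(=O)cc(-c3ccc(O)cc3)oc2c1 | intermediate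
3 | 5-(benzyloxy)-2-[4-(benzyloxy)phenyl]-7-(methoxymethoxy)-4H-chromen-4-one | COCOc1cc(OCc2ccccc2)c2c(=O)cc(-c3ccc(OCc4ccccc4)cc3)oc2c1 | intermediate
4 | 5-(benzyloxy)-2-[4-(benzyloxy)phenyl]-8-iodo-7-(methoxymethoxy)-4H-chromen-4-one | COCOc1cc(OCc2ccccc2)c2c(=O)cc(-c3ccc(OCc4ccccc4)cc3)oc2c1I | intermediate
5 | 1-[4-(benzyloxy)phenyl]ethanone | CC(=O)c1ccc(OCc2ccccc2)cc1 | starting material
6 | 5-(benzyloxy)-2-[4-(benzyloxy)phenyl]-8-{2-[4-(benzyloxy)phenyl]-2-oxoethyl}-7-(methoxymethoxy)-4H-chromen-4-one | O=C(Cc1c(OCOC)cc(OCc2ccccc2)c2c(=O)cc(-c3ccc(OCc4ccccc4)cc3)oc12)c1ccc(OCc2ccccc2)cc1 | intermediate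
7 | 1,3-bis(benzyloxy)-5-bromobenzene | Brc1cc(OCc2ccccc2)cc(OCc2ccccc2)c1 | starting material
8 | 2,4-bis(benzyloxy)-6-bromobenzaldehyde | O=Cc1c(Br)cc(OCc2ccccc2)cc1OCc1ccccc1 | intermediate
9 | 3-[2,4-bis(benzyloxy)-6-bromophenyl]-1-[4-(benzyloxy)phenyl]-3-hydroxy-2-(Fl)propan-1-one, mixture of stereoisomers | O=C(c1ccc(OCc2ccccc2)cc1)C(c1c(OCOC)cc(OCc2ccccc2)c2c(=O)cc(-c3ccc(OCc4ccccc4)cc3)oc12)C(O)c1c(Br)cc(OCc2ccccc2)cc1OCc1ccccc1 | intermediate
10 | 1-[2,4-bis(benzyloxy)-6-bromophenyl]-3-[4-(benzyloxy)phenyl]-2-(Fl)propane-1,3-dione | O=C(c1ccc(OCc2ccccc2)cc1)C(c1c(OCOC)cc(OCc2ccccc2)c2c(=O)cc(-c3ccc(OCc4ccccc4)cc3)oc12)C(=O)c1c(Br)cc(OCc2ccccc2)cc1OCc1ccccc1 | intermediate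
11 | (3R)-1-[2,4-bis(benzyloxy)-6-bromophenyl]-3-[4-(benzyloxy)phenyl]-3-hydroxy-2-(Fl)propan-1-one, epimers at chain C2 | O[C@@H](c1ccc(OCc2ccccc2)cc1)C(c1c(OCOC)cc(OCc2ccccc2)c2c(=O)cc(-c3ccc(OCc4ccccc4)cc3)oc12)C(=O)c1c(Br)cc(OCc2ccccc2)cc1OCc1ccccc1 | intermediate
12 | (1S,3R)-1-[2,4-bis(benzyloxy)-6-bromophenyl]-3-[4-(benzyloxy)phenyl]-2-(Fl)propane-1,3-diol, 1,3-syn diol, epimers at chain C2 | O[C@@H](c1ccc(OCc2ccccc2)cc1)C(c1c(OCOC)cc(OCc2ccccc2)c2c(=O)cc(-c3ccc(OCc4ccccc4)cc3)oc12)[C@H](O)c1c(Br)cc(OCc2ccccc2)cc1OCc1ccccc1 | intermediate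
13 | (2R,4S)-5,7-bis(benzyloxy)-2-[4-(benzyloxy)phenyl]-3-(Fl)chroman-4-ol, epimers at C3 | O[C@@H]1c2c(OCc3ccccc3)cc(OCc3ccccc3)cc2O[C@@H](c2ccc(OCc3ccccc3)cc2)C1c1c(OCOC)cc(OCc2ccccc2)c2c(=O)cc(-c3ccc(OCc4ccccc4)cc3)oc12 | intermediate
14 | (2R)-5,7-bis(benzyloxy)-2-[4-(benzyloxy)phenyl]-3-(Fl)chroman-4-one, mixture of C3 epimers | O=C1c2c(OCc3ccccc3)cc(OCc3ccccc3)cc2O[C@@H](c2ccc(OCc3ccccc3)cc2)C1c1c(OCOC)cc(OCc2ccccc2)c2c(=O)cc(-c3ccc(OCc4ccccc4)cc3)oc12 | intermediate (not isolated)
15 | (2R,3S)-5,7-bis(benzyloxy)-2-[4-(benzyloxy)phenyl]-3-(Fl)chroman-4-one, 2,3-trans | O=C1c2c(OCc3ccccc3)cc(OCc3ccccc3)cc2O[C@@H](c2ccc(OCc3ccccc3)cc2)[C@@H]1c1c(OCOC)cc(OCc2ccccc2)c2c(=O)cc(-c3ccc(OCc4ccccc4)cc3)oc12 | intermediate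
16 | (2R,3S)-5,7-bis(benzyloxy)-2-[4-(benzyloxy)phenyl]-3-{5-(benzyloxy)-2-[4-(benzyloxy)phenyl]-7-hydroxy-4-oxo-4H-chromen-8-yl}chroman-4-one | O=C1c2c(OCc3ccccc3)cc(OCc3ccccc3)cc2O[C@@H](c2ccc(OCc3ccccc3)cc2)[C@@H]1c1c(O)cc(OCc2ccccc2)c2c(=O)cc(-c3ccc(OCc4ccccc4)cc3)oc12 | intermediate
17 | sodium 5-(benzyloxy)-2-[4-(benzyloxy)phenyl]-8-{(2R,3S)-5,7-bis(benzyloxy)-2-[4-(benzyloxy)phenyl]-4-oxochroman-3-yl}-4-oxo-4H-chromen-7-yl sulfate | O=C1c2c(OCc3ccccc3)cc(OCc3ccccc3)cc2O[C@@H](c2ccc(OCc3ccccc3)cc2)[C@@H]1c1c(OS(=O)(=O)[O-])cc(OCc2ccccc2)c2c(=O)cc(-c3ccc(OCc4ccccc4)cc3)oc12.[Na+] | intermediate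
18 | CNP0271389.1, 5-hydroxy-2-(4-hydroxyphenyl)-8-[(2R,3S)-5,7-dihydroxy-2-(4-hydroxyphenyl)-4-oxochroman-3-yl]-4-oxo-4H-chromen-7-yl hydrogen sulfate | O=C1c2c(O)cc(O)cc2O[C@@H](c2ccc(O)cc2)[C@@H]1c1c(OS(=O)(=O)O)cc(O)c2c(=O)cc(-c3ccc(O)cc3)oc12 | target

Total step count: 14. Longest linear sequence: 13 steps (steps 1–4 and 6–14, from apigenin); step 5 is the side branch.

Steps most likely to fail

Step 10 (key step). C–O reductive elimination at the hindered secondary benzylic alkoxide may be too slow, so that hydrodebromination, sequestration of copper by the chelating 1,3-diol or oxidation of a benzylic carbinol takes over. The fallback sets out from diol 12 and returns at flavanol 13, forming the same O1–C8a bond by palladium catalysis: Pd(OAc)2, 2-(di-tert-butylphosphino)-1,1'-binaphthyl, Cs2CO3, toluene, 70 °C. Oxidative addition of C8a–Br to zerovalent palladium and C–O reductive elimination from the divalent aryl palladium alkoxide replace the copper cycle, which changes the metal and the bond-forming elementary step rather than solvent or temperature. No new compound arises (F0).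

Step 4. Oxidative addition and C–C reductive elimination at the doubly ortho-substituted iodide may fail, leading to hydrodeiodination of 4 or self-condensation of ketone 5. The fallback sets out from iodide 4 and returns at deoxybenzoin 6 with the polarity reversed. Miyaura borylation (B2pin2, PdCl2(dppf), KOAc, dioxane, 90 °C) turns 4 into the aryl nucleophile 5-(benzyloxy)-2-[4-(benzyloxy)phenyl]-7-(methoxymethoxy)-8-(pinacolboryl)-4H-chromen-4-one F1. Suzuki–Miyaura coupling of this boronate with commercial 2-bromo-1-[4-(benzyloxy)phenyl]ethanone (Pd(OAc)2, PPh3, K3PO4, THF/H2O, 50 °C) then gives 6, so that no ketone enolate has to approach the hindered aryl palladium centre.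

Step 8. Turnover may be poor or facial selectivity eroded at a ketone whose α-carbon carries two very large groups, and conjugate reduction of the flavone may compete. The fallback sets out from diketone 10 and returns at hydroxy ketone 11 by Corey–Bakshi–Shibata reduction: 2-methyl-CBS-oxazaborolidine (20 mol%, as whichever enantiomer delivers the (R)-carbinol), BH3·SMe2, THF, −20 °C, the oxazaborolidine enantiomer being confirmed by a trial run. Here a boron Lewis acid binds and activates the unhindered carbonyl and delivers hydride from coordinated borane, in place of the outer-sphere Ru–H/N–H transfer. The di-ortho-substituted ketone should again stay untouched, and the configuration at the epimerisable carbon is immaterial. No new compound arises (F0).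

Further compounds

F0 | step 10 | none | none
F1 | step 4 | 5-(benzyloxy)-2-[4-(benzyloxy)phenyl]-7-(methoxymethoxy)-8-(4,4,5,5-tetramethyl-1,3,2-dioxaborolan-2-yl)-4H-chromen-4-one | COCOc1cc(OCc2ccccc2)c2c(=O)cc(-c3ccc(OCc4ccccc4)cc3)oc2c1B1OC(C)(C)C(C)(C)O1
F0 | step 8 | none | none
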